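Its constants were set for the occasion; the flask was simulated.

The constants 0.0349 M⁻¹ min⁻¹ and 0.0407 M⁻¹ min⁻¹ belong to the two competing attacks of reagent on dissolved starting material.

    starting material + reagent → first product + by-product (k1 = 0.0349 M⁻¹ min⁻¹)
    starting material + reagent → other mono adduct + by-product (k2 = 0.0407 M⁻¹ min⁻¹)
    reagent + first product → bis adduct + by-product (k3 = 0.0147 M⁻¹ min⁻¹)
    reagent + other mono adduct → bis adduct + by-product (k4 = 0.00128 M⁻¹ min⁻¹)
    solid substrate ⇌ starting material, rate k5*(cs5 - [starting material]) while solid is left; crystals form when [starting material] > cs5 (cs5 = 0.18 M, k5 = 0.314 min⁻¹)

solid substrate 0.50 M; reagent 1.10 equiv; time 40 min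

- dawn: doubling the solubility in step 5, all else as stated
- spring: doubling the dissolution coefficient of step 5, all else as stated
- summer: doubling the amount of reagent, all else as stated

1. the first product standing at 40 min, as a percentage of the solid substrate charged
2. the change that raises the amount of first product at 40 min, in percent of the solid substrate charged most ("none" if none brings more than 2 percentage points) (dawn / spring / summer / none)
3. amount of first product at 40 min, in percent of the solid substrate charged, after summer

- as a solid, counted per litre of solution: solid substrate
- at the start none of the solid substrate is in solution
- run time (flask): 40 min

The symmetric case is the zero of the scale: equal constants give each mono adduct 0.5 of what reacts. The split, the part of reacted starting material that becomes first product (its selectivity), is 46.2 %.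

My own chain begins with the dissolved level. Reaction empties the solution at 0.0416 min⁻¹ at the reagent's charge, less than the dissolution coefficient 0.314 min⁻¹, so starting material is taken at saturation, 36.0 % of the charge. Reagent then decays as a pseudo-first-order species. First product, out on average for 20.0 min, keeps 85.1 % against step 3. The split then gives 18.1 %.

The weak link is saturation itself. Balancing dissolution against reaction puts the level at 31.8 % of the charge, so 38.2 % of the reagent reacts and first product comes to 16.5 %. Reacted and dissolved substrate together make 73.8 % of the charge, less than the charge, so by this reckoning solid is still there at 40 min.

With the reagent doubled, the same chain gives 25.7 %. At doubled solubility saturation stands at 72.0 % of the charge, so the solid's lasting is in question, and my reckoning ranks no changes.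

The forecast gives 16 %, summer and 26.3 %, calling its choice “a narrow call from rough estimates”.

The flask gives 16.4 %, and summer wins with 11 percentage points, ahead of dawn at 8.4 points and spring at 1.1 points, reaching 26.9 %; the forecast held. In this flask the split applied to what has reacted, first product, other mono adduct and bis adduct together, gives 18.4 % at 40.0 min. First product, made 4.81 times faster than it is used up at that time, stands below that figure.

For the neighbour flask with 0.440 equiv of reagent, the same chain gives 7.69 %. That neighbour flask holds 7.38 % of first product.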